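## Retrosynthetic overview
1. The C5 quaternary ether (Me exo, chain endo, cis to the lactone) comes from Me⁻ attack on the convex face of the bicyclic oxocarbenium derived from methyl ketal 15.
2. Lactone 15 comes from oxidative excision of the enone arm of cis-fused hydrobenzofuranone 11, with the C3a–C4 bond replaced by a C–O bond with retention.
3. Ketal 11 comes from a desymmetrising hemiketal oxa-Michael on the prochiral dienone 9. This closes the THF ring first and sets the absolute configuration.
4. Dienone 9 comes from dearomative para-alkylation of p-cresol with enol silane 7. Enol silane 7 comes from Ph(CH2)10-ketone 5, which is built from 1,10-dibromodecane and PhMgBr.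

**Assumptions.**
- The ketal carbon in 11, 13 and 15 is carried as an epimeric mixture, because Step 8 removes that stereocentre by ionisation.
- TRIP is used as the enantiomer that gives the (3aS,7aR) sense of 11.

## Route

**Step 1**
Reactants: 1 (1,10-dibromodecane, 3 equiv), 2 (phenylmagnesium bromide)
Product: 3 (10-bromodecyl)benzene
Conditions: Li2CuCl4 (5 mol %), THF, 0 °C → rt
Reagents that add atoms: phenylmagnesium bromide, Br[Mg]c1ccccc1 (compound 2)
Why: Cu-catalysed Kumada–Kochi coupling; excess symmetrical dibromide 1 makes mono-arylation statistical, which breaks the symmetry of 1. No stereocentre is formed.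

**Step 2**
Reactants: 3, 4 (N-methoxy-N-methylacetamide)
Product: 5 (12-phenyldodecan-2-one)
Conditions: Mg, THF, reflux; then 4, 0 °C → rt
Reagents that add atoms: N-methoxy-N-methylacetamide, CON(C)C(C)=O (compound 4)
Why: Grignard formation followed by Weinreb ketone synthesis; the chelated tetrahedral intermediate prevents over-addition. No stereocentre is formed.

**Step 3**
Reactants: 5, 6 (chlorotrimethylsilane)
Product: 7 (kinetic silyl enol ether, CH2=C(OTMS)R)
Conditions: LDA, THF, −78 °C; then 6, −78 °C → rt
Reagents that add atoms: chlorotrimethylsilane, C[Si](C)(C)Cl (compound 6)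
Why: Kinetic deprotonation of the methyl side of a methyl ketone gives the terminal enol silane; no stereocentre is formed.

**Step 4**
Reactants: 7, 8 (p-cresol)
Product: 9 (4-methyl-4-(2-oxo-12-phenyldodecyl)cyclohexa-2,5-dien-1-one)
Conditions: PhI(OAc)2 (1.1 equiv), HFIP, −40 → 0 °C
Reagents that add atoms: none
Why: Proposed new method: PIDA oxidises p-cresol to a phenoxenium ion, and the enol silane attacks at the methyl-bearing para carbon, giving the achiral, symmetric (prochiral) 4,4-disubstituted dienone. This breaks the aromaticity of the cresol ring. The closest known reactions are Kita-type hypervalent-iodine dearomatisation of p-substituted phenols with allylsilanes and oxidative phenol–enolate coupling.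

**Step 5**
Reactants: 9, 10 (methanol)
Product: 11 (3aS,7aR)-2-methoxy-3a-methyl-2-(10-phenyldecyl)-3,3a,7,7a-tetrahydro-1-benzofuran-6(2H)-one
Conditions: TRIP (10 mol %, whichever enantiomer delivers 3aS,7aR), MeOH (3 equiv), toluene, 0 °C → rt, 48 h
Reagents that add atoms: methanol, CO (compound 10)
Why: Proposed new method: the chiral phosphoric acid promotes hemiketal formation from the ketone and MeOH and delivers the hemiketal OH to one enantiotopic enone β-carbon by 5-exo oxa-Michael, which breaks the symmetry of 9. This fixes the quaternary C3a and C7a, and the cis ring fusion is forced by the 5-exo closure. The ketal carbon is epimeric and irrelevant. The closest known reactions are CPA-catalysed desymmetrising oxa-Michael of cyclohexadienones and hemiketal/oxa-Michael cascades.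

**Step 6**
Reactants: 11, 12 (ozone)
Product: 13 (2R,3R)-2-(2,3-dioxopropyl)-5-methoxy-3-methyl-5-(10-phenyldecyl)oxolan-3-yl formate
Conditions: O3 (1.1 equiv), CH2Cl2/MeOH 4:1, −78 °C; then Ac2O, DMAP (cat.), pyridine, −78 → 25 °C
Reagents that add atoms: ozone, O=[O+][O-] (compound 12)
Why: Proposed new method: ozonolysis in MeOH puts the carbonyl oxide on the β-carbon, giving the α-methoxy hydroperoxide at C4. Acylation triggers Criegee rearrangement with migration of tertiary C3a to oxygen with retention, giving the formate, and the other terminus stays as the α-keto aldehyde. The closest known reactions are ozonolysis–Criegee sequences on quaternary-carbon alkenes and enone ozonolysis of cholest-4-en-3-one.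

**Step 7**
Reactants: 13, 14 (hydrogen peroxide)
Product: 15 (3aR,6aR)-5-methoxy-6a-methyl-5-(10-phenyldecyl)tetrahydrofuro[3,2-b]furan-2(3H)-one
Conditions: 30% H2O2, K2CO3, MeOH, 0 °C; then HCl/MeOH to pH 2, 25 °C
Reagents that add atoms: hydrogen peroxide, OO (compound 14)
Why: H2O2 cleaves the α-keto aldehyde to the carboxylic acid (known 1,2-dicarbonyl cleavage), and K2CO3/MeOH removes the formate to free the tertiary alcohol. Acidification lactonises the cis γ-hydroxy acid onto the same face, so the lactone is cis-fused and the ring-fusion stereocentres are preserved.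

**Step 8**
Reactants: 15, 16 (dimethylzinc)
Product: 17 (target, plakortolide ether)
Conditions: Me2Zn (4 equiv), TiCl4 (4 equiv, giving Me2TiCl2), CH2Cl2, −30 → 0 °C
Reagents that add atoms: dimethylzinc, C[Zn]C (compound 16)
Why: Reetz-type Lewis-acid ionisation of the ketal (both epimers) gives the bicyclic oxocarbenium, and Me is delivered to the convex face. This puts Me exo and the chain endo, as in the target, and the lactone is inert to Me2TiCl2. The angular methyl lies on the same face, so selectivity may be only moderate; the minor C5 epimer is removed by chromatography.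

## Compound list
1 | 1,10-dibromodecane | BrCCCCCCCCCCBr | starting material
2 | phenylmagnesium bromide | Br[Mg]c1ccccc1 | starting material
3 | (10-bromodecyl)benzene | BrCCCCCCCCCCc1ccccc1 | intermediate
4 | N-methoxy-N-methylacetamide | CON(C)C(C)=O | starting material
5 | 12-phenyldodecan-2-one | CC(=O)CCCCCCCCCCc1ccccc1 | intermediate
6 | chlorotrimethylsilane | C[Si](C)(C)Cl | starting material
7 | trimethyl{[12-phenyldodec-1-en-2-yl]oxy}silane | C=C(O[Si](C)(C)C)CCCCCCCCCCc1ccccc1 | intermediate
8 | p-cresol | Cc1ccc(O)cc1 | starting material
9 | 4-methyl-4-(2-oxo-12-phenyldodecyl)cyclohexa-2,5-dien-1-one | CC1(CC(=O)CCCCCCCCCCc2ccccc2)C=CC(=O)C=C1 | intermediate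
10 | methanol | CO | starting material
11 | (3aS,7aR)-2-methoxy-3a-methyl-2-(10-phenyldecyl)-3,3a,7,7a-tetrahydro-1-benzofuran-6(2H)-one (C2 epimers) | COC1(CCCCCCCCCCc2ccccc2)C[C@@]2(C)C=CC(=O)C[C@H]2O1 | intermediate
12 | ozone | O=[O+][O-] | starting material
13 | (2R,3R)-2-(2,3-dioxopropyl)-5-methoxy-3-methyl-5-(10-phenyldecyl)oxolan-3-yl formate (C5 epimers) | O=CC(=O)C[C@H]1OC(OC)(CCCCCCCCCCc2ccccc2)C[C@@]1(C)OC=O | intermediate
14 | hydrogen peroxide | OO | starting material
15 | (3aR,6aR)-5-methoxy-6a-methyl-5-(10-phenyldecyl)tetrahydrofuro[3,2-b]furan-2(3H)-one (C5 epimers) | COC1(CCCCCCCCCCc2ccccc2)C[C@@]2(C)OC(=O)C[C@H]2O1 | intermediate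
16 | dimethylzinc | C[Zn]C | starting material
17 | plakortolide ether, (3aR,5S,6aR)-5,6a-dimethyl-5-(10-phenyldecyl)tetrahydrofuro[3,2-b]furan-2(3H)-one | C[C@]1(CCCCCCCCCCc2ccccc2)C[C@@]2(C)OC(=O)C[C@H]2O1 | target

## Totals
Total steps: 8. Longest linear sequence: 8 (from 1,10-dibromodecane).

## Three steps most likely to fail
1. **Step 5 (enantioselective hemiketal oxa-Michael).** Ketone hemiketals are present at very low concentration, and the reaction is reversible.
   Fallback: cyclise with achiral DBU/MeOH to give (±)-11, then separate the enantiomers of 15 by preparative chiral SFC; the ketal epimers converge in Step 8.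
2. **Step 4 (dearomative para-alkylation).** The phenoxenium ion may react at the ortho carbon instead, giving a rearomatised ortho-alkylated phenol, or PIDA may oxidise the enol silane directly.
   Fallback: Pd-catalysed dearomative para-allylation of p-cresol with 2-(10-phenyldecyl)allyl methyl carbonate, then chemoselective ozonolysis (1.0 equiv, −78 °C) of the 1,1-disubstituted alkene to give ketone 9.
3. **Step 6 (ozonolysis/Criegee).** Dehydration of the α-methoxy hydroperoxide to the methyl ester may outcompete migration of the tertiary carbon.
   Fallback: reductive ozonolysis (O3; PPh3), then Baeyer–Villiger of the α-quaternary aldehyde with mCPBA/NaHCO3 to give the formate (peracid instead of hydroperoxide acylation), then Step 7.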